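(The readings come from a simulation from invented constants, noise included.)

Set the flask beside the north run, which looks nearly the same: equal solid substrate, but reagent at 0.950 of the solid substrate charged in the flask and 0.480 in the north run.

| setting | north | south-west | flask |
|---|---|---|---|
| solid substrate | 0.10 M | 0.10 M | 0.10 M |
| reagent | 0.048 M | 0.19 M | 0.0950 M |
| remark | run made earlier | run made earlier |  |
| time |  |  | 2.5 min |

| run | time / min | target / % |
|---|---|---|
| north | 0.833 | 19.5 |
| north | 1.50 | 21.8 |
| north | 2.50 | 22.5 |
| north | 3.00 | 22.5 |
| south-west | 0.417 | 38.2 |
| south-west | 1.00 | 51.7 |
| south-west | 2.00 | 56.0 |
| south-west | 3.00 | 56.5 |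

(readings scatter by 0.3 percentage points)

- target at 2.5 min, in percent of the solid substrate charged
- the change that raises the amount of target at 2.5 min, in percent of the solid substrate charged most ("none" if none brings more than 2 percentage points) (alder / cedar / oak / none)
- amount of target at 2.5 min, in percent of the solid substrate charged, after alder

- alder: doubling the dissolution coefficient of the solid substrate, all else as stated
- cedar: doubling the amount of reagent, all else as stated
- oak: doubling the solubility of the solid substrate, all else as stated

Take one reagent per target. The north run reads 22.5% at 2.50 min and 22.5% at 3.00 min, so it has stopped below what its reagent could give. Read reagent as the limiting reagent there, because solid substrate charged exceeds reagent charged. Now name the quantity to carry: the capture, the fraction of charged reagent that ends as target.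

north: 0.469

south-west: 0.297

flask, midway by the logarithm of the reagent charge: 0.384

target in the flask = capture × reagent charged / solid substrate charged = 36.5%

So expect the flask to end above the north run, with more reagent charged but a lower capture.

The forecast says 37%, 0.50 percentage points above my figure, names oak as the best change and gives 41% after alder. Its ground for the choice: “Oak doubles the dissolved concentration, hence the rate at every stage”.

The flask gives 37.6%, and the best change is cedar, worth 19 points against 3.9 points for oak, with 39.2% after alder.

    dissolved substrate + reagent → target (k = 0.300 L mol⁻¹ s⁻¹)
    2 reagent → homo dimer (k = 0.140 L mol⁻¹ s⁻¹)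
    solid substrate ⇌ dissolved substrate, rate k3*(cs3 - [dissolved substrate]) while solid is left; crystals form when [dissolved substrate] > cs3 (solubility = 0.0750 M, k = 0.360 s⁻¹)
    reagent → side product (k = 0.0160 s⁻¹)

At 2.50 min the flask holds 0.280% of its reagent, and its capture comes to 0.396 beside my 0.384. Now take the same flask with 0.25 M of solid substrate and unchanged reagent. The carried capture gives 14.6% of that larger charge. That neighbour gives 15.3%, with 54.7% still solid and 0.196% of its reagent left.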